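A small charge of incoming ligand, the same in both earlier runs, can be counted seat by seat, so we count what it fails to fill.

| setting | teal | grey | flask |
|---|---|---|---|
| starting complex | 0.36 M | 0.57 M | 0.26 M |
| incoming ligand | 0.26 M (fed, over 80 s) | 0.26 M (fed, over 80 s) | 0.260 M (fed, over 80 s) |
| remark | run made earlier | run made earlier |  |
| time |  |  | 12 min |

- teal (time / min: complex with three exchanged / %, complex with one exchanged / %): 3.00: 4.4, 52.2; 6.00: 3.3, 53.3; 8.00: 2.9, 53.0; 12.0: 3.6, 52.2; 15.0: 3.3, 52.9
- grey (time / min: complex with three exchanged / %, complex with one exchanged / %): 1.00: 0.4, 28.0; 2.00: 1.1, 38.3; 4.00: 0.9, 41.0; 8.00: 1.0, 39.6; 15.0: 0.6, 40.2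

(each reading ± 0.5 percentage points)

- candidate steps: complex with two exchanged + incoming ligand <-> leaving ligand + complex with three exchanged; starting complex + incoming ligand <-> leaving ligand + complex with one exchanged; complex with one exchanged + incoming ligand <-> leaving ligand + complex with two exchanged; starting complex <-> dormant form; complex with three exchanged -> over-reaction product
- the reaction counts as stopped when no species that holds the starting complex changes by six tenths of a point or more over the second half of the time

- which holds at 12 min: what has brought the reaction to rest, or that it has not come to rest (all of the starting complex has reacted / forward and back rates have come level / the incoming ligand has run out first / it is still moving)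
- how much complex with three exchanged there is at 12 min, in percent of the starting complex charged
- how much complex with one exchanged there is at 12 min, in percent of the starting complex charged

1. Feed, the first rung. In the grey run at 1.00 min, 81.8% of the ligand fed so far already sits on complex with one exchanged, so exchange keeps up with the 80 s feed.
2. Rest, the next rung. The teal run reads 52.2% of that complex at 3.00 min and 52.9% at 15.0 min, which is flat within a scatter of 0.5 percentage points.
3. Over-reaction, the last rung. Complex with three exchanged in the teal run reads 3.3% at 6.00 min and 3.3% at 15.0 min, so no drift shows.
4. The count. Take the last two readings of each run, with one ligand on complex with one exchanged and three on complex with three exchanged. The grey run then leaves 7.27% of its ligand charge uncounted, and the teal run 12.9%. We call this fraction left over the unplaced ligand: it is ligand still free, or ligand on complex with two exchanged or on over-reaction product.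
5. Our reckoning. Placed on complex with two exchanged, the teal share would make that complex read 4.66%, above the 3.45% of complex with three exchanged. Yet the forecast's fit has the third step faster than the second. So we take some ligand to stand free on a flat curve, with forward and back rates level (equilibrium). A straight line in equivalents gives the flask 18.8% unplaced.
6. The forecast: the incoming ligand has run out first, with 10% (7% to 13%) of complex with three exchanged and 59% (54% to 63%) of complex with one exchanged. In its words: “An equilibrium fit works almost as well, so the end state is not proven.” We part from it on the end.

In the flask at 12 min, forward and back rates have come level: it holds 9.06% of complex with three exchanged and 57.1% of complex with one exchanged, and the largest change of a share over the second half is 0.11 points. Its unplaced ligand is 15.7% against our 18.8%, and 8.5% of the ligand charge is still left at 12.0 min.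

    complex with two exchanged + incoming ligand ⇌ leaving ligand + complex with three exchanged (K = 31.0, k = 3.08 L mol⁻¹ s⁻¹)
    starting complex + incoming ligand ⇌ leaving ligand + complex with one exchanged (K = 25.9, k = 1.01 L mol⁻¹ s⁻¹)
    complex with one exchanged + incoming ligand ⇌ leaving ligand + complex with two exchanged (K = 0.594, k = 1.30 L mol⁻¹ s⁻¹)
    starting complex ⇌ dormant form (K = 0.280, k = 0.0180 s⁻¹)
    complex with three exchanged → over-reaction product (k = 4.95 × 10⁻⁵ s⁻¹)

The neighbouring flask holds 0.44 M of starting complex, so 0.591 equiv of incoming ligand. The same line gives it 10.1% unplaced, and its 47.5% of complex with one exchanged and 2.00% of complex with three exchanged give 9.48%, with 4.6% of its ligand charge left at 12.0 min.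

Readings and results are simulated with constants of no real substance; scatter was added.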